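**Retrosynthetic overview**
- Key disconnection: ring C is cut at three bonds at once (C4a–C4, C4–C3, O1–C2) into a ring A ortho-iodophenol, carbon monoxide and a ring B aryl acetylene. These are joined in one palladium-catalysed carbonylative alkynylation/6-endo annulation, so no acetophenone, chalcone or 1,3-diketone is used.
- Ring A: the pentaoxygenated pattern comes from Thiele–Winter acetoxylation of 2,3-dimethoxy-1,4-benzoquinone, with regiochemistry fixed by symmetry. The new 1,2-diol (future 5,6-OH) is held as a diphenylmethylene ketal, leaving one free OH (future O1) and one free CH (iodinated, future C4a).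
- Ring B: 2-hydroxy-6-methoxybenzaldehyde already distinguishes 2'-OH from 6'-OMe; benzylation and Ohira–Bestmann homologation give the alkyne.
- Endgame: one hydrogenolysis removes the benzyl ether and the ketal together.
- Ring order: rings A and B are carried as preformed benzene rings; ring C is formed in the key step, one step before the end.

Assumption: the target has no stereocentre and its C2–C1' axis is not configurationally stable, so it is achiral; "single enantiomer" is taken to mean exactly the constitution of the given SMILES.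

**Route**

Step 1
Reactants: 1 2,3-dimethoxyphenol
Product: 2 2,3-dimethoxy-1,4-benzoquinone
Conditions: (KSO3)2NO (2.5 equiv), KH2PO4 buffer, H2O/acetone, 0 °C to rt
Reagents that add atoms: potassium nitrosodisulfonate (Fremy's salt), [K+].[K+].[O]N(S(=O)(=O)[O-])S(=O)(=O)[O-]
Why: Teuber oxidation, in which the phenoxyl radical is trapped by a second nitroxide radical at the free para position and the adduct collapses to the para-quinone; no stereocentre is formed.

Step 2
Reactants: 2 2,3-dimethoxy-1,4-benzoquinone
Product: 3 5,6-dimethoxybenzene-1,2,4-triyl triacetate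
Conditions: Ac2O, H2SO4 (cat.), 0 °C to 40 °C
Reagents that add atoms: acetic anhydride, CC(=O)OC(C)=O
Why: Thiele–Winter acetoxylation, in which the acid-activated quinone takes up acetate by conjugate addition at one of its two symmetry-equivalent free positions and the resulting arene is peracetylated, so only one regioisomer can form; no stereocentre.

Step 3
Reactants: 3 5,6-dimethoxybenzene-1,2,4-triyl triacetate
Product: 4 5,6-dimethoxybenzene-1,2,4-triol
Conditions: conc. HCl (cat.), degassed MeOH, reflux, Ar; evaporate and use crude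
Reagents that add atoms: none
Why: Acid-catalysed transesterification (methanolysis) removes the three aryl acetates without exposing the oxidation-prone triol to base and air; no stereocentre.

Step 4
Reactants: 4 5,6-dimethoxybenzene-1,2,4-triol
Product: 5 6,7-dimethoxy-2,2-diphenyl-1,3-benzodioxol-5-ol
Conditions: Ph2CCl2 (1.2 equiv), Ph2O, 175 °C, N2 sweep
Reagents that add atoms: dichlorodiphenylmethane, ClC(Cl)(c1ccccc1)c1ccccc1
Why: Catechol diphenylmethylene ketal formation (double substitution at the gem-dichloride) can close a five-membered ring only on the vicinal 1,2-diol, so the isolated 4-OH stays free; no stereocentre.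

Step 5
Reactants: 5 6,7-dimethoxy-2,2-diphenyl-1,3-benzodioxol-5-ol
Product: 6 4-iodo-6,7-dimethoxy-2,2-diphenyl-1,3-benzodioxol-5-ol
Conditions: NIS (1.05 equiv), MeCN, 0 °C, dark
Reagents that add atoms: N-iodosuccinimide, O=C1CCC(=O)N1I
Why: Electrophilic aromatic iodination occurs at the only free ring position, which is ortho to the free phenol and strongly activated; no stereocentre.

Step 6
Reactants: 7 2-hydroxy-6-methoxybenzaldehyde
Product: 8 2-(benzyloxy)-6-methoxybenzaldehyde
Conditions: BnBr, K2CO3, DMF, 60 °C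
Reagents that add atoms: benzyl bromide, BrCc1ccccc1
Why: Williamson ether synthesis on the phenoxide protects the future 2'-OH as a hydrogenolysable benzyl ether; no stereocentre.

Step 7
Reactants: 8 2-(benzyloxy)-6-methoxybenzaldehyde
Product: 10 1-(benzyloxy)-2-ethynyl-3-methoxybenzene, via diazoalkene 9 (not isolated)
Conditions: dimethyl (1-diazo-2-oxopropyl)phosphonate, K2CO3, MeOH, 0 °C to rt
Reagents that add atoms: dimethyl (1-diazo-2-oxopropyl)phosphonate (Ohira–Bestmann reagent), COP(=O)(OC)C(=[N+]=[N-])C(C)=O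
Why: Ohira–Bestmann (Seyferth–Gilbert) homologation, in which the diazomethylphosphonate anion released by methanolysis olefinates the non-enolisable aldehyde to diazoalkene 9, and loss of N2 with 1,2-hydrogen shift gives the terminal alkyne; no stereocentre.

Step 8
Reactants: 6 4-iodo-6,7-dimethoxy-2,2-diphenyl-1,3-benzodioxol-5-ol; 10 1-(benzyloxy)-2-ethynyl-3-methoxybenzene (1.5 equiv)
Product: 13 7-[2-(benzyloxy)-6-methoxyphenyl]-4,5-dimethoxy-2,2-diphenyl-9H-[1,3]dioxolo[4,5-f]chromen-9-one, via ynone 11 (not isolated), via enaminone 12 (not isolated)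
Conditions: PdCl2(dppf) (5 mol %; dppf = 1,1'-bis(diphenylphosphino)ferrocene), CO (10 bar), Et2NH, 100 °C, copper-free
Reagents that add atoms: carbon monoxide, [C-]#[O+]
Why: Carbonylative Sonogashira coupling/annulation cascade, in which zerovalent palladium (formed in situ from the divalent precatalyst) inserts into the C–I bond, CO insertion and alkynylation give ynone 11, Et2NH adds to give enaminone 12, and the ortho-phenol then closes 6-endo with loss of Et2NH, which directs the reaction to the flavone and away from the aurone; no stereocentre.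

Step 9
Reactants: 13 7-[2-(benzyloxy)-6-methoxyphenyl]-4,5-dimethoxy-2,2-diphenyl-9H-[1,3]dioxolo[4,5-f]chromen-9-one
Product: 14 5,6,2'-trihydroxy-7,8,6'-trimethoxyflavone
Conditions: H2 (1 atm), Pd(OH)2/C, THF/MeOH 1:1, rt; filter and work up under Ar
Reagents that add atoms: none
Why: Catalytic hydrogenolysis cleaves the benzylic C–O bonds of both the benzyl ether and the diphenylmethylene ketal, while the aryl methyl ethers and the pyranone ring are inert under these mild conditions; no stereocentre.

**Compound list**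

1 | 2,3-dimethoxyphenol | COc1cccc(O)c1OC | starting material
2 | 2,3-dimethoxy-1,4-benzoquinone | COC1=C(OC)C(=O)C=CC1=O | intermediate
3 | 5,6-dimethoxybenzene-1,2,4-triyl triacetate | COc1c(OC)c(OC(C)=O)cc(OC(C)=O)c1OC(C)=O | intermediate
4 | 5,6-dimethoxybenzene-1,2,4-triol | COc1c(OC)c(O)cc(O)c1O | intermediate
5 | 6,7-dimethoxy-2,2-diphenyl-1,3-benzodioxol-5-ol | COc1c(O)cc2OC(c3ccccc3)(c3ccccc3)Oc2c1OC | intermediate
6 | 4-iodo-6,7-dimethoxy-2,2-diphenyl-1,3-benzodioxol-5-ol | COc1c(O)c(I)c2OC(c3ccccc3)(c3ccccc3)Oc2c1OC | intermediate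
7 | 2-hydroxy-6-methoxybenzaldehyde | COc1cccc(O)c1C=O | starting material
8 | 2-(benzyloxy)-6-methoxybenzaldehyde | COc1cccc(OCc2ccccc2)c1C=O | intermediate
9 | 1-(benzyloxy)-2-(2-diazoethenyl)-3-methoxybenzene (diazoalkene) | COc1cccc(OCc2ccccc2)c1C=C=[N+]=[N-] | intermediate
10 | 1-(benzyloxy)-2-ethynyl-3-methoxybenzene | COc1cccc(OCc2ccccc2)c1C#C | intermediate
11 | 3-[2-(benzyloxy)-6-methoxyphenyl]-1-(5-hydroxy-6,7-dimethoxy-2,2-diphenyl-1,3-benzodioxol-4-yl)prop-2-yn-1-one (ynone) | COc1c(O)c(C(=O)C#Cc2c(OC)cccc2OCc2ccccc2)c2OC(c3ccccc3)(c3ccccc3)Oc2c1OC | intermediate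
12 | (E)-3-[2-(benzyloxy)-6-methoxyphenyl]-3-(diethylamino)-1-(5-hydroxy-6,7-dimethoxy-2,2-diphenyl-1,3-benzodioxol-4-yl)prop-2-en-1-one (enaminone; double-bond geometry labile) | COc1c(O)c(C(=O)/C=C(/N(CC)CC)c2c(OC)cccc2OCc2ccccc2)c2OC(c3ccccc3)(c3ccccc3)Oc2c1OC | intermediate
13 | 7-[2-(benzyloxy)-6-methoxyphenyl]-4,5-dimethoxy-2,2-diphenyl-9H-[1,3]dioxolo[4,5-f]chromen-9-one (target with 5,6-O-diphenylmethylene and 2'-O-benzyl protection) | COc1cccc(OCc2ccccc2)c1-c1cc(=O)c2c3OC(c4ccccc4)(c4ccccc4)Oc3c(OC)c(OC)c2o1 | intermediate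
14 | 5,6,2'-trihydroxy-7,8,6'-trimethoxyflavone | COc1cccc(O)c1-c1cc(=O)c2c(O)c(O)c(OC)c(OC)c2o1 | target

**Step count and risks**

Total step count: 9. Longest linear sequence: 7 steps (steps 1, 2, 3, 4, 5, 8, 9).

Step 8 is the most likely to fail. Iodide 6 is electron-rich and flanked by two oxygen substituents, and alkyne 10 is 2,6-disubstituted. Oxidative addition may therefore be slow, and direct alkynylation to a benzofuran, aminocarbonylation to the diethylamide, or 5-exo closure to the aurone may compete. The fallback builds the same ynone without palladium or CO; it sets out from 5 (with 10) and comes back to the route at 13. Magnesium-phenoxide-directed ortho-formylation of 5 (MgCl2, Et3N, paraformaldehyde, MeCN, reflux) gives 5-hydroxy-6,7-dimethoxy-2,2-diphenyl-1,3-benzodioxole-4-carbaldehyde F1. Addition of the lithium acetylide of 10 (n-BuLi, THF, −78 °C, 2.2 equiv) gives racemic 4-{3-[2-(benzyloxy)-6-methoxyphenyl]-1-hydroxyprop-2-yn-1-yl}-6,7-dimethoxy-2,2-diphenyl-1,3-benzodioxol-5-ol F2. MnO2 in CH2Cl2 oxidises F2 to ynone 11, now isolated, and Et2NH in EtOH at 60 °C closes it through 12 to 13.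

Step 2 is the second risk. Both carbonyls of quinone 2 are vinylogous esters, so the conjugate acetoxylation may be sluggish or give tar under the strongly acidic conditions. The fallback sets out from 2 and comes back at 4. Nucleophilic epoxidation of the unsubstituted ring C=C bond (H2O2, Na2CO3, aqueous EtOH, 0 °C) gives cis-3,4-dimethoxy-7-oxabicyclo[4.1.0]hept-3-ene-2,5-dione F3. Acid-catalysed epoxide opening and enolisation (H2SO4 cat., AcOH) gives 2-hydroxy-5,6-dimethoxy-1,4-benzoquinone F4. Reduction with Na2S2O4 (water/EtOAc, Ar) then gives triol 4.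

Step 9 is the third risk. The ketal is hydrogenolysed more slowly than the benzyl ether, prolonged exposure may saturate the C2–C3 bond, and the catechol product is air-sensitive. The fallback is non-reductive, sets out from 13 and comes back at 14. Hydrolysis of the ketal in AcOH/H2O 4:1 at reflux gives 2-[2-(benzyloxy)-6-methoxyphenyl]-5,6-dihydroxy-7,8-dimethoxy-4H-chromen-4-one F5. Debenzylation with BCl3 and pentamethylbenzene as cation scavenger (CH2Cl2, −78 °C) then gives 14.

Further compounds
F1 | step 8 | 5-hydroxy-6,7-dimethoxy-2,2-diphenyl-1,3-benzodioxole-4-carbaldehyde | COc1c(O)c(C=O)c2OC(c3ccccc3)(c3ccccc3)Oc2c1OC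
F2 | step 8 | racemic 4-{3-[2-(benzyloxy)-6-methoxyphenyl]-1-hydroxyprop-2-yn-1-yl}-6,7-dimethoxy-2,2-diphenyl-1,3-benzodioxol-5-ol | COc1c(O)c(C(O)C#Cc2c(OC)cccc2OCc2ccccc2)c2OC(c3ccccc3)(c3ccccc3)Oc2c1OC
F3 | step 2 | cis-(1R,6S)-3,4-dimethoxy-7-oxabicyclo[4.1.0]hept-3-ene-2,5-dione (meso) | COC1=C(OC)C(=O)[C@@H]2O[C@@H]2C1=O
F4 | step 2 | 2-hydroxy-5,6-dimethoxy-1,4-benzoquinone | COC1=C(OC)C(=O)C(O)=CC1=O
F5 | step 9 | 2-[2-(benzyloxy)-6-methoxyphenyl]-5,6-dihydroxy-7,8-dimethoxy-4H-chromen-4-one | COc1cccc(OCc2ccccc2)c1-c1cc(=O)c2c(O)c(O)c(OC)c(OC)c2o1
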